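## Retrosynthetic overview

1. Target 8 comes from the tri-O-benzyl (E)-stilbene 7 by one global hydrogenation. This turns C=C into CH2CH2 and three OBn groups into OH.
2. Stilbene 7 comes from a single four-component norbornene/palladium coupling, which is the new step. It forms the C2–benzyl, C6–benzyl and C1–vinyl bonds of ring A from aryl iodide 3, two molecules of benzylic chloride 4 and styrene 5.
3. Iodide 3 comes from 3-bromo-5-methoxyphenol 1 by O-benzylation and Br-to-I exchange, so the OH/OMe difference on ring A is fixed from the first step.
4. No ring is built. All four benzene rings are bought intact, and ring A is the hub that receives the C2/C6 benzyl groups first and the C1 side chain last.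

Assumption: the SMILES is taken as authoritative (ring A: 3-OH, 5-OMe, 2,6-bis(4-hydroxybenzyl); ring B: 3′-OMe). It has no stereocentre, so the target is achiral and needs no enantiocontrol; the only stereo-element in the route, the (E)-alkene of 7, is erased in step 4.

## Route

**Step 1**
Reactants: 1 3-bromo-5-methoxyphenol
Product: 2 1-(benzyloxy)-3-bromo-5-methoxybenzene
Conditions: BnBr (1.1 equiv), K2CO3 (2 equiv), acetone, reflux, 6 h
Reagents that add atoms: benzyl bromide, BrCc1ccccc1
Why: Williamson ether synthesis on the only acidic OH, and the aryl bromide and the methyl ether are inert to K2CO3.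

**Step 2**
Reactants: 2 1-(benzyloxy)-3-bromo-5-methoxybenzene
Product: 3 1-(benzyloxy)-3-iodo-5-methoxybenzene
Conditions: CuI (5 mol %), N,N′-dimethylethane-1,2-diamine (10 mol %), NaI (2 equiv), 1,4-dioxane, 110 °C, 24 h
Reagents that add atoms: sodium iodide, [Na+].[I-]
Why: Copper-catalysed aromatic Finkelstein halogen exchange is pulled to the iodide because NaBr precipitates from dioxane, and both ethers are untouched.

**Step 3**
Reactants: 3 1-(benzyloxy)-3-iodo-5-methoxybenzene; 4 4-(benzyloxy)benzyl chloride (two molecules are built in, 3 equiv used); 5 3-methoxystyrene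
Product: 7 (E)-3-(benzyloxy)-2,6-bis[4-(benzyloxy)benzyl]-3′,5-dimethoxystilbene, via 2,6-dibenzylated arylpalladium iodide 6 (not isolated)
Conditions: Pd(OAc)2 (10 mol %), norbornene (4 equiv), K2CO3 (6 equiv), dry DMA, 60 °C, argon; 5 (1.5 equiv) added by syringe pump over 8 h
Reagents that add atoms: none
Why: Proposed new method: this is a doubly ortho-benzylative Catellani–Heck coupling on an aryl iodide whose two ortho C–H bonds are each flanked by a meta alkoxy group, a substrate class not yet shown to be difunctionalised by norbornene/palladium catalysis, with a benzylic chloride as the twofold electrophile; zerovalent palladium inserts into the carbon–iodine bond of 3, norbornene carbopalladation brings divalent palladium next to an ortho C–H bond acidified by the adjacent oxygen so that carbonate-assisted metalation closes the five-membered aryl–norbornyl palladacycle, phosphine-free conditions leave only solvent on the site beside the small rotatable alkoxy group, the electron-rich palladacycle attacks the SN2-active chloride 4 to give tetravalent palladium that reductively eliminates the aryl–CH2 bond, excess norbornene and a starved feed of 5 return any prematurely released mono-benzylated arylpalladium to the cycle for the second ortho position, the 2,6-disubstituted aryl then expels norbornene by beta-carbon elimination to give 6, and Mizoroki–Heck insertion of 5 with beta-hydride elimination gives the (E)-alkene; the closest known reaction type is the Catellani ortho,ortho′-dialkylation/Heck vinylation of meta-unsubstituted aryl iodides with primary alkyl halides.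

**Step 4**
Reactants: 7 (E)-3-(benzyloxy)-2,6-bis[4-(benzyloxy)benzyl]-3′,5-dimethoxystilbene
Product: 8 3-hydroxy-2,6-bis(4-hydroxybenzyl)-3′,5-dimethoxybibenzyl (target)
Conditions: H2 (3 atm), 10% Pd/C, THF–MeOH 1:1, rt, 16 h
Reagents that add atoms: none
Why: Heterogeneous catalytic hydrogenation saturates the disubstituted alkene and hydrogenolyses the three aryl benzyl ethers in one operation, while aryl methyl ethers and diarylmethane C–C bonds are inert and no stereocentre is created.

## Compound list

1 | 3-bromo-5-methoxyphenol | COc1cc(O)cc(Br)c1 | starting material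
2 | 1-(benzyloxy)-3-bromo-5-methoxybenzene | COc1cc(Br)cc(OCc2ccccc2)c1 | intermediate
3 | 1-(benzyloxy)-3-iodo-5-methoxybenzene | COc1cc(I)cc(OCc2ccccc2)c1 | intermediate
4 | 4-(benzyloxy)benzyl chloride | ClCc1ccc(OCc2ccccc2)cc1 | starting material
5 | 3-methoxystyrene | COc1cccc(C=C)c1 | starting material
6 | {3-(benzyloxy)-2,6-bis[4-(benzyloxy)benzyl]-5-methoxyphenyl}palladium iodide (divalent palladium, solvent ligands omitted, not isolated) | COc1cc(OCc2ccccc2)c(Cc2ccc(OCc3ccccc3)cc2)c([Pd]I)c1Cc1ccc(OCc2ccccc2)cc1 | intermediate
7 | (E)-3-(benzyloxy)-2,6-bis[4-(benzyloxy)benzyl]-3′,5-dimethoxystilbene | COc1cccc(/C=C/c2c(Cc3ccc(OCc4ccccc4)cc3)c(OCc3ccccc3)cc(OC)c2Cc2ccc(OCc3ccccc3)cc2)c1 | intermediate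
8 | 3-hydroxy-2,6-bis(4-hydroxybenzyl)-3′,5-dimethoxybibenzyl | COc1cccc(CCc2c(Cc3ccc(O)cc3)c(O)cc(OC)c2Cc2ccc(O)cc2)c1 | target

## Step count and risks

Total step count: 4. Longest linear sequence: 4 steps (1 → 2 → 3 → 7 → 8).

**Step 3 (the proposed new step)** is the most likely to fail.
- The alkoxy-flanked ortho positions may resist palladation or alkylation, which would give the direct Heck product or a mono-benzylated stilbene.
- Intermediate 6 may close onto a benzyl ring to give a fluorene.
- Chloride 4 may be consumed by zerovalent palladium.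

The fallback uses known chemistry, sets out from 3 (and from 4 for the benzyl donor) and comes back at 7. Iodine–magnesium exchange of 3 with iPrMgCl·LiCl (THF, −20 °C) gives [3-(benzyloxy)-5-methoxyphenyl]magnesium chloride F1. Quenching with DMF and then dilute HCl gives 3-(benzyloxy)-5-methoxybenzaldehyde F2. NBS (2.2 equiv, MeCN, 0 °C to rt) brominates the two positions para to an oxygen, before ring B is present, to give 3-(benzyloxy)-2,6-dibromo-5-methoxybenzaldehyde F3. Horner–Wadsworth–Emmons olefination with diethyl (3-methoxybenzyl)phosphonate (KOtBu, THF, 0 °C to rt) gives (E)-3-(benzyloxy)-2,6-dibromo-3′,5-dimethoxystilbene F4. Zinc insertion into 4 (Zn dust, LiCl, THF, rt) gives [4-(benzyloxy)benzyl]zinc chloride F5. A twofold Negishi coupling of F4 with F5 (2.6 equiv, Pd(OAc)2 4 mol %, SPhos 8 mol %, THF, 50 °C) then delivers 7.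

**Step 4** may fail in two ways.
- The alkene is shielded by two ortho benzyl groups and may reduce slowly.
- Traces of iodide may poison the catalyst, leaving mixtures of partly debenzylated material.

The fallback sets out from 7 and comes back at 8, and it separates the two tasks. Homogeneous hydrogenation with [Ir(cod)(PCy3)(py)]PF6 (2 mol %, H2 1 atm, CH2Cl2, rt) saturates only the alkene to give 3-(benzyloxy)-2,6-bis[4-(benzyloxy)benzyl]-3′,5-dimethoxybibenzyl F6. Lewis-acid debenzylation with BCl3 (6 equiv) and pentamethylbenzene (9 equiv) as cation scavenger (CH2Cl2, −78 °C) then removes the three benzyl ethers without touching the methyl ethers and gives 8.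

**Step 2** may stop at an incomplete equilibrium exchange, which leaves a bromide/iodide mixture that is hard to separate. The fallback sets out from 2 and comes back at 3, and it replaces catalytic exchange by stoichiometric metalation. Bromine–lithium exchange with n-BuLi (1.05 equiv, THF, −78 °C) gives [3-(benzyloxy)-5-methoxyphenyl]lithium F7, which is quenched with I2 (1.1 equiv, THF, −78 °C to rt) to give 3.

## Further compounds

F1 | step 3 | [3-(benzyloxy)-5-methoxyphenyl]magnesium chloride | COc1cc(OCc2ccccc2)cc([Mg]Cl)c1
F2 | step 3 | 3-(benzyloxy)-5-methoxybenzaldehyde | COc1cc(C=O)cc(OCc2ccccc2)c1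
F3 | step 3 | 3-(benzyloxy)-2,6-dibromo-5-methoxybenzaldehyde | COc1cc(OCc2ccccc2)c(Br)c(C=O)c1Br
F4 | step 3 | (E)-3-(benzyloxy)-2,6-dibromo-3′,5-dimethoxystilbene | COc1cccc(/C=C/c2c(Br)c(OCc3ccccc3)cc(OC)c2Br)c1
F5 | step 3 | [4-(benzyloxy)benzyl]zinc chloride | Cl[Zn]Cc1ccc(OCc2ccccc2)cc1
F6 | step 4 | 3-(benzyloxy)-2,6-bis[4-(benzyloxy)benzyl]-3′,5-dimethoxybibenzyl | COc1cccc(CCc2c(Cc3ccc(OCc4ccccc4)cc3)c(OCc3ccccc3)cc(OC)c2Cc2ccc(OCc3ccccc3)cc2)c1
F7 | step 2 | [3-(benzyloxy)-5-methoxyphenyl]lithium | [Li]c1cc(OC)cc(OCc2ccccc2)c1
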